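An hour of catalyst is the unit this flask spends, so we count what one turn of the catalyst costs.

substrate 0.032 M; coupling partner 0.0960 M; free catalyst 0.80 mM; time 12 h

    substrate + free catalyst ⇌ catalyst intermediate A (K1 = 66 M⁻¹, k1 = 5690 M⁻¹ h⁻¹)
    coupling partner + catalyst intermediate A → catalyst intermediate B (k2 = 403 M⁻¹ h⁻¹)
    catalyst intermediate B ⇌ released group + catalyst intermediate C (K3 = 0.00687 M, k3 = 6.89 h⁻¹)
    catalyst intermediate C → free catalyst + product (k4 = 662 h⁻¹)
    coupling partner + released group ⇌ idle adduct, settled at all times (K5 = 740 M⁻¹)

* part of the substrate that has reacted at 12 h
* share of the unused coupling partner that is free and not bound as idle adduct, at 12 h

- for released group the idle adduct is counted in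
- run time (flask): 12 h

For one catalyst we add the release from catalyst intermediate B, the last step to product, the wait for coupling partner, and the wait for substrate, lengthened by catalyst intermediate A falling back. At the charge this sum is 0.190 h, and we call it the turn time. The release takes 0.145 h of it, so at the charge it is the rate-limiting step. The rate is the catalyst charged over the turn time, and the turn lengthens as substrate and partner fall, so the charge gives our bound from above. At that pace the substrate would pass in 7.61 h, less than the 12 h allowed, so this bound is complete conversion.

For the bound from below we let each turn take two partners, one consumed and one bound as idle adduct, and neglect the return of released group. The turn time then integrates over [substrate] in closed form, and bringing [substrate] down to 0.800 mM takes 12.0 h, about the run time. So we expect at least about 97.5% reacted.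

The forecast says 97.5% and 54.7%, reasoning that “each turnover takes about two partner equivalents”, which puts its conversion at our lower edge.

For this flask the simulation gives 97.6% and 53.7%, so the conversion lies inside the bracket and both forecast numbers stand within tolerance.

This flask averaged 0.307 h per turn, longer than the turn time at the charge. The neighbour flask has a quarter of the catalyst, 2.0 × 10⁻⁴ M, with the other charges and the time held. There the same turn time at the charge, our bound from above, allows 39.4% of the substrate in 12 h. That neighbour flask reaches 37.7%.

(Its constants were drawn at random within sensible limits; what happens was integrated by code.)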